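**Retrosynthetic overview**
- The only strategic disconnection is the ester C–O bond, giving pentacosanoic acid and tyrosol, both commercial.
- No ring is formed; the benzene ring is bought in tyrosol.
- The free phenol is left unprotected; a lipase acylates the primary aliphatic OH selectively.

Assumption: the target has no stereocentre and is achiral, so "single enantiomer" calls for no stereocontrol.

**Route**

Step 1
Reactants: 1 pentacosanoic acid; 2 tyrosol, 2-(4-hydroxyphenyl)ethanol
Product: 3 2-(4-hydroxyphenyl)ethyl pentacosanoate
Conditions: Novozym 435 (immobilised Candida antarctica lipase B, about 20 wt %), 2 (3 equiv), 4 Å molecular sieves, toluene/2-methyl-2-butanol 4:1, 65 °C, 48 h; filter hot, crystallise from MeOH (excess 2 stays in solution)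
Reagents that add atoms: none
Why: Lipase-catalysed chemoselective esterification, in which the enzyme transfers the acyl group of 1 to the primary aliphatic alcohol of 2 but not to the phenol, while the sieves remove water to drive the equilibrium; no stereocentre is created.

Checks on the route:
- The product has the C25 acyl chain, the ester oxygen, the CH2CH2 linker and the para-hydroxyphenyl ring, which matches the target SMILES.
- The equation is 1 + 2 → 3 + H2O, with every atom accounted for.
- The phenol, the only other functional group, is inert to the lipase at 65 °C, and 2-methyl-2-butanol is a tertiary alcohol that the enzyme does not acylate.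

**Compound list**
1 | pentacosanoic acid | CCCCCCCCCCCCCCCCCCCCCCCCC(=O)O | starting material
2 | tyrosol, 2-(4-hydroxyphenyl)ethanol | OCCc1ccc(O)cc1 | starting material
3 | 2-(4-hydroxyphenyl)ethyl pentacosanoate | CCCCCCCCCCCCCCCCCCCCCCCCC(=O)OCCc1ccc(O)cc1 | target

**Totals**
Total step count: 1. Longest linear sequence: 1.

**Steps most likely to fail**
The route has a single step, so only step 1 can be ranked. Its risks are slow turnover of the very long, poorly soluble acid 1 and incomplete conversion, which would leave acid that is hard to separate from the waxy ester.

Fallback for step 1: this sets out from compound 2 and comes back to the route at compound 3. It replaces the chemoselective enzymatic acylation with a protecting-group approach. Tyrosol 2 is benzylated at the phenol only (BnBr, K2CO3, acetone, reflux), because the carbonate deprotonates the phenol but not the aliphatic alcohol. This gives 2-[4-(benzyloxy)phenyl]ethanol F1. Steglich esterification of the free primary alcohol with acid 1 (EDC·HCl, catalytic DMAP, CH2Cl2/THF, 40 °C) then gives 2-[4-(benzyloxy)phenyl]ethyl pentacosanoate F2. Hydrogenolysis of the benzyl ether (H2 1 atm, Pd/C as 10 wt % palladium metal on carbon, EtOAc/THF, 40 °C) leaves the non-benzylic ester untouched and delivers target 3.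

**Further compounds**
F1 | step 1 | 2-[4-(benzyloxy)phenyl]ethanol | OCCc1ccc(OCc2ccccc2)cc1
F2 | step 1 | 2-[4-(benzyloxy)phenyl]ethyl pentacosanoate | CCCCCCCCCCCCCCCCCCCCCCCCC(=O)OCCc1ccc(OCc2ccccc2)cc1
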